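I convert everything to millimolar.

common to all: free enzyme 3.5 µM
- spring: starting material 18 mM; second substrate 42 mM; run made earlier
- midnight: starting material 26 mM; second substrate 42 mM; run made earlier
- flask: starting material 35 mM; second substrate 42.0 mM; time 6.0 min

| run | time / min | target / % | starting material / % |
|---|---|---|---|
| spring | 0.167 | 12.3 | 86.4 |
| spring | 0.417 | 20.5 | 74.5 |
| spring | 1.00 | 22.4 | 65.0 |
| spring | 2.50 | 10.7 | 62.5 |
| spring | 6.00 | 1.9 | 61.6 |
| midnight | 0.167 | 9.5 | 90.6 |
| midnight | 0.417 | 14.3 | 83.1 |
| midnight | 1.00 | 14.7 | 75.3 |
| midnight | 2.50 | 6.9 | 72.5 |
| midnight | 6.00 | 1.2 | 73.7 |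

(standard deviation of a reading: 0.5 percentage points)

- time, not beyond 6.0 min, at which the flask holds most target
- the amount of target, in percent of the starting material charged, at that time

I read the last rows first. At 6.00 min the spring run has used 6.91 mM of its starting material and the midnight run 6.84 mM, although midnight was charged with 1.44 times as much. Use has nearly stopped, yet spring still holds 61.6%. So I take the amount used to follow the enzyme, equal in both runs, and not the charge.

Dividing the spring reading by the 3.5 µM of enzyme charged gives N = 1970, the turnovers one enzyme gives on average before it stops, its turnover capacity. With this second substrate charge, I expect control to change hands where the charge of starting material meets N times the enzyme, and spring already stands above that, with a charge larger than the amount used. The flask has the same enzyme, so I expect it to use 6.91 mM, which is 19.7% of its charge.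

The target column goes by millimolar too: at 1.00 min, 4.03 mM in spring and 3.82 mM at midnight. At 0.417 min it reads 3.69 mM and 3.72 mM, and by 6.00 min spring is down to 0.342 mM. I place the peak between those two early times. The flask has the same second substrate charge as the runs, and the readings at 1.00 min, carried to the flask, give about 11.2% of its charge, a figure read beside the peak and not at it.

The forecast says 11.9% (10.8% to 13%) at 0.72 min (0.55 min to 0.9 min), a little higher than my figure, on the ground that the flask “should therefore follow the same mM curve”.

The flask holds most target at 0.664 min, with 12.3% of its charge.

    first complex ⇌ loaded enzyme + first product (K = 0.0249 M, k = 698 s⁻¹)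
    second complex → free enzyme + target (k = 130 s⁻¹)
    second substrate + loaded enzyme ⇌ second complex (K = 632 M⁻¹, k = 2.69 × 10⁵ M⁻¹ s⁻¹)
    second substrate + target → over-reaction product (k = 0.330 M⁻¹ s⁻¹)
    starting material + free enzyme ⇌ first complex (K = 41.1 M⁻¹, k = 6.71 × 10⁵ M⁻¹ s⁻¹)
    second complex → spent catalyst (k = 0.0660 s⁻¹)

At 6.00 min the flask still holds 80% of its starting material. For the neighbour flask with 0.014 mM of free enzyme, N gives 27.6 mM used, so 21.0% left, and at 6.00 min that neighbour holds 21% of its starting material.

The runs are simulated with constants of no real substance; scatter was added.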